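(Readings and results are calculated from invented constants; the scatter is artificial.)

Two runs could not name a mechanism, so I asked them for a single exponent. In these closed flasks the electrophile meets protonated nucleophile and solid base, and the charges differ in [protonated nucleophile].

all flasks: electrophile 0.10 M
- blue: protonated nucleophile 0.22 M; solid base 0.080 M; run made earlier
- green: protonated nucleophile 0.39 M; solid base 0.080 M; run made earlier
- Saturday's: protonated nucleophile 0.380 M; solid base 0.0800 M; time 10 d
- Monday's: protonated nucleophile 0.560 M; solid base 0.0800 M; time 10 d
- Tuesday's: protonated nucleophile 0.250 M; solid base 0.0800 M; time 10 d

- blue (time / d: electrophile / %, target / %): 2.50: 85, 10; 5.00: 71, 23; 8.00: 58, 35; 10.0: 49, 42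
- green (time / d: electrophile / %, target / %): 2.50: 83, 16; 5.00: 69, 25; 8.00: 49, 36; 10.0: 41, 45

(each reading ± 1.5 percentage points)

- solid base is a solid; its amount is given per volume of the solution
- at the start none of the solid base is in solution

- part of the electrophile that has reacted at the end, Saturday's
- part of the electrophile that has reacted at the end, Monday's
- part of the electrophile that has reacted at the end, Tuesday's
- what raising the concentration of protonated nucleophile from its lowest to its highest value here does to the part of the electrophile that has reacted (changes below 5 percentage points count as none) (it rises / no change / it falls)

I treated the loss of electrophile as pseudo-first-order, with k equal to minus the logarithm of the fraction left, divided by the time. The last readings gave 0.0713 /d for the blue run and 0.0892 /d for the green run. The logarithm of their ratio over that of the concentrations gave 0.390. This is the apparent order, the exponent by which k grows with [protonated nucleophile] at these charges of electrophile and solid base; it is a reading and carries their scatter.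

Scaling the blue k by it, I reckoned 58.6% reacted for Saturday's, 64.2% for Monday's and 52.8% for Tuesday's. That is a rise of 11 percentage points from Tuesday's to Monday's, above the margin.

The forecast, citing “an apparent order near 0.4”, gave slightly lower figures: 58%, 63% and 52%, and for the trend, it rises.

The flasks gave 57.6%, 63.3% and 52.1%; from Tuesday's to Monday's it rises, by 11 points. My reckoning used one constant and one exponent, without the equations below.

    solid base ⇌ free base, rate k1*(cs1 - [free base]) while solid is left; crystals form when [free base] > cs1 (solubility = 27.0 mM, k = 0.0127 /h)
    electrophile + acid set free → side product (k = 1.02 /M/h)
    electrophile + nucleophile → acid set free + target (k = 0.713 /M/h)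
    nucleophile + acid set free ⇌ protonated nucleophile, settled at all times (K = 1.48 × 10⁵ /M)
    acid set free + free base ⇌ salt of the base, settled at all times (K = 1.53 × 10⁵ /M)
    acid set free → by-product carried off (k = 0.0615 /h)

Monday's reached 63.3%. At 10.0 d Monday's held 49.6% target and 13.6% side product, against 44.1% and 8.02% in Tuesday's; I had read the exponent from the loss of electrophile, which counts both. Carried from Tuesday's result to Monday's charge, 0.390 gives 63.5%.

For a neighbour of Monday's flask, charged as Monday's but with 0.95 M of protonated nucleophile, the same scaling gives 71.7% reacted. The simulation gave 71.8%, with 18.0% as side product.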